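**Strategy.** Each terminal ring (A and A′) is disconnected at the two bonds joining its O=C–CMe2–C=O carbons to the ketone-derived C–C(=O)–C unit, whose one α-carbon carries the CH2 bridge to ring B. In one operation a 2,2-dimethylmalonyl half-ester chloride is attached to both α-carbons of each 3-oxobutyl arm of a nona-O-methyl B–C–B′ trimer, which forms four C–C bonds and both trione rings. The step exploits the non-enolisable, symmetric CMe2 carbon of rings A and A′: either bonding order gives the same ring. The precursor is a bis(methylene)-linked tris(trimethoxybenzene) with two 3-oxobutyl arms and three free aryl positions kept for late butyrylation.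

Key step: step 8

Remark: the enolised trione rings are treated as one compound irrespective of the tautomer drawn; no compound of the main route has a stereocentre.

Step 1
Reactants: 1 1,3,5-trimethoxybenzene; 2 methyl vinyl ketone
Product: 3 4-(2,4,6-trimethoxyphenyl)butan-2-one
Conditions: AuCl3 (1 mol %), MeCN, rt; 1 in threefold excess
Reagents that add atoms: none
Why: Friedel–Crafts-type hydroarylation (conjugate addition) of the triply activated arene to the enone should stop at the monoadduct when 1 is in excess, leaving two equivalent free ring positions.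

Step 2
Reactants: 1 1,3,5-trimethoxybenzene
Product: 4 2,4,6-trimethoxybenzene-1,3-dicarbaldehyde
Conditions: Cl2CHOMe (4 equiv), TiCl4 (4.5 equiv), CH2Cl2, 0 °C → rt; ice/H2O
Reagents that add atoms: dichloromethyl methyl ether, COC(Cl)Cl; water, O
Why: Twofold Rieche formylation should be possible because the ring is activated by three methoxy groups, while the third position is shut down by two carbonyl-level substituents; all ring positions of 1 are equivalent, so only one dialdehyde can form.

Step 3
Reactants: 4 2,4,6-trimethoxybenzene-1,3-dicarbaldehyde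
Product: 5 3-(hydroxymethyl)-2,4,6-trimethoxybenzaldehyde
Conditions: NaBH4 (0.3 equiv), THF/EtOH, −20 °C; aq. NH4Cl; unreacted 4 recycled
Reagents that add atoms: none
Why: Borohydride monoreduction of a dialdehyde, in which each formyl group of 4 is activated toward hydride by the other, an activation lost after the first reduction, so a limited charge of hydride at low temperature should stop at the hydroxy aldehyde.

Step 4
Reactants: 5 3-(hydroxymethyl)-2,4,6-trimethoxybenzaldehyde; 3 4-(2,4,6-trimethoxyphenyl)butan-2-one
Product: 6 2,4,6-trimethoxy-3-[2,4,6-trimethoxy-3-(3-oxobutyl)benzyl]benzaldehyde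
Conditions: CF3CO2H (2 equiv), CH2Cl2, 0 °C → rt; slow addition of 5 to 3 (3 equiv); excess 3 recovered
Reagents that add atoms: none
Why: Friedel–Crafts benzylation in which acid ionises the benzylic alcohol to a cation stabilised by two ortho and one para methoxy groups and one of the two equivalent free positions of 3 captures it; the formyl group keeps the ring of 5 from acting as a nucleophile, so self-condensation is suppressed, and the excess of 3 should keep a second benzylation of the product minor.

Step 5
Reactants: 6 2,4,6-trimethoxy-3-[2,4,6-trimethoxy-3-(3-oxobutyl)benzyl]benzaldehyde; 3 4-(2,4,6-trimethoxyphenyl)butan-2-one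
Product: 7 1,3-bis[2,4,6-trimethoxy-3-(3-oxobutyl)benzyl]-2,4,6-trimethoxybenzene (nona-O-methyl B–C–B′ trimer with two 3-oxobutyl arms)
Conditions: 3 (3 equiv), Et3SiH (1.5 equiv), CF3CO2H (5 equiv), CH2Cl2, 0 °C; excess 3 recovered
Reagents that add atoms: none
Why: Reductive Friedel–Crafts benzylation (ionic hydrogenation), in which the protonated aldehyde is attacked by a free position of 3 and the resulting diarylmethyl cation, too hindered by four ortho methoxy groups to take up another arene, accepts hydride from the silane; the other order of events, hydride first and arene capture of the benzylic cation second, ends at the same diarylmethane, and the dialkyl ketones should be reduced far more slowly.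

Step 6
Reactants: 8 dimethyl 2,2-dimethylmalonate
Product: 9 3-methoxy-2,2-dimethyl-3-oxopropanoic acid
Conditions: KOH (1.0 equiv), MeOH, rt; then aq. HCl
Reagents that add atoms: potassium hydroxide, [K+].[OH-]
Why: Monosaponification with one equivalent of hydroxide should stop at the half ester, since the carboxylate formed deactivates the second, hindered ester.

Step 7
Reactants: 9 3-methoxy-2,2-dimethyl-3-oxopropanoic acid
Product: 10 methyl 3-chloro-2,2-dimethyl-3-oxopropanoate
Conditions: (COCl)2 (1.3 equiv), DMF (cat.), CH2Cl2, 0 °C → rt; distillation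
Reagents that add atoms: oxalyl chloride, O=C(Cl)C(Cl)=O
Why: Acid chloride formation through Vilsmeier-type activation should be clean because the quaternary α-carbon excludes ketene formation.

Step 8
Reactants: 7 nona-O-methyl B–C–B′ trimer with two 3-oxobutyl arms; 10 methyl 3-chloro-2,2-dimethyl-3-oxopropanoate
Product: 13 nona-O-methyl deacyl pentamer bearing both 4,4-dimethylcyclohexane-1,3,5-trione rings, via bis(lithium enolate) 11 (not isolated), via bis(diketo ester) 12 (not isolated)
Conditions: LiN(SiMe3)2 (4.6 equiv), THF, −78 °C; 10 (2.3 equiv), −78 → −40 °C; LiN(i-Pr)2 (5 equiv), −78 → 0 °C; aq. HCl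
Reagents that add atoms: none
Why: LiN(SiMe3)2 enolises both ketones and each enolate carbon attacks the acid chloride carbonyl of 10, the spare amide base converting every new 1,3-diketone at once into its lithium chelate so that no enolate is lost to proton transfer; LiN(i-Pr)2 then removes the remaining α-hydrogen beyond the ketone, and the resulting 1,3-diketone dianion adds through its terminal carbon to the methyl ester and expels methoxide. The closest known chemistry is Claisen-type C-acylation of ketone lithium enolates by acid chlorides followed by intramolecular (Dieckmann-type) γ-acylation of a β-diketone dianion by an ester, the established (3+3) entry to 2,2-dialkylcyclohexane-1,3,5-triones. Rings A and A′ each close 6-exo-trig at the ester carbonyl. No stereocentre is formed, since the carbons that become sp3 on bond formation end as enol or enolate carbons. The step needs C- over O-acylation, which a tight lithium enolate in THF at low temperature favours, and any O-closure to an enol lactone should be reopened by the liberated methoxide and drained into the stabilised trione enolate. Regiochemistry needs no control, because the CMe2 carbon cannot enolise and the dimethylmalonyl unit is symmetric, so whichever α-carbon of the ketone is acylated first, closure through the other gives the same trione.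

Step 9
Reactants: 13 nona-O-methyl deacyl pentamer (bis-trione)
Product: 14 nona-O-methyl pentamer with a butanoyl group on each trione ring
Conditions: butyric acid (2.4 equiv), DCC (2.4 equiv), DMAP (2.4 equiv), CH2Cl2, rt; dilute HCl work-up
Reagents that add atoms: butyric acid, CCCC(=O)O
Why: Steglich-type activation with DMAP-mediated acyl transfer to carbon is the standard C-acylation of cyclic 1,3-diones; the acyl group should settle on the unsubstituted ring carbon between two carbonyls, the only site where the product can enolise to a chelated β-triketone.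

Step 10
Reactants: 14 nona-O-methyl pentamer with butanoyl triones
Product: 15 nona-O-methyl ether of the target (five butanoyl groups)
Conditions: butyryl chloride (6 equiv), TiCl4 (8 equiv), CH2Cl2, −20 → 0 °C; H2O
Reagents that add atoms: butyryl chloride, CCCC(Cl)=O
Why: Friedel–Crafts acylation at the single free position of each aryl ring, which is ortho/para to three methoxy groups, so the constitution is fixed; low temperature should limit acid-induced exchange of the diarylmethane bridges, and loss of a methyl group ortho to a new ketone would be harmless because all ethers are cleaved next.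

Step 11
Reactants: 15 nona-O-methyl ether of the target
Product: 16 target CNP0188003.0
Conditions: BBr3 (20 equiv), CH2Cl2, −78 °C → rt; ice/H2O
Reagents that add atoms: none
Why: BBr3 ether cleavage should remove all nine methyl groups, the six ortho to aryl ketones with chelation assistance and the three flanked by two benzylic carbons because they are twisted out of conjugation and basic; the acyl triones carry no ether and are only complexed.

**Compound list**

1 | 1,3,5-trimethoxybenzene | COc1cc(OC)cc(OC)c1 | starting material
2 | methyl vinyl ketone (but-3-en-2-one) | CC(=O)C=C | starting material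
3 | 4-(2,4,6-trimethoxyphenyl)butan-2-one | CC(=O)CCc1c(OC)cc(OC)cc1OC | intermediate
4 | 2,4,6-trimethoxybenzene-1,3-dicarbaldehyde | COc1cc(OC)c(C=O)c(OC)c1C=O | intermediate
5 | 3-(hydroxymethyl)-2,4,6-trimethoxybenzaldehyde | COc1cc(OC)c(CO)c(OC)c1C=O | intermediate
6 | 2,4,6-trimethoxy-3-[2,4,6-trimethoxy-3-(3-oxobutyl)benzyl]benzaldehyde | CC(=O)CCc1c(OC)cc(OC)c(Cc2c(OC)cc(OC)c(C=O)c2OC)c1OC | intermediate
7 | 1,3-bis[2,4,6-trimethoxy-3-(3-oxobutyl)benzyl]-2,4,6-trimethoxybenzene | CC(=O)CCc1c(OC)cc(OC)c(Cc2c(OC)cc(OC)c(Cc3c(OC)cc(OC)c(CCC(C)=O)c3OC)c2OC)c1OC | intermediate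
8 | dimethyl 2,2-dimethylmalonate | COC(=O)C(C)(C)C(=O)OC | starting material
9 | 3-methoxy-2,2-dimethyl-3-oxopropanoic acid | COC(=O)C(C)(C)C(O)=O | intermediate
10 | methyl 3-chloro-2,2-dimethyl-3-oxopropanoate | COC(=O)C(C)(C)C(Cl)=O | intermediate
11 | dilithium bis(enolate) of 7, each arm as CH2=C(OLi)– | [Li]OC(=C)CCc1c(OC)cc(OC)c(Cc2c(OC)cc(OC)c(Cc3c(OC)cc(OC)c(CCC(=C)O[Li])c3OC)c2OC)c1OC | intermediate
12 | bis(diketo ester), each arm extended to ArCH2CH2C(O)CH2C(O)CMe2CO2Me (present in the flask as its lithium diketonate) | COC(=O)C(C)(C)C(=O)CC(=O)CCc1c(OC)cc(OC)c(Cc2c(OC)cc(OC)c(Cc3c(OC)cc(OC)c(CCC(=O)CC(=O)C(C)(C)C(=O)OC)c3OC)c2OC)c1OC | intermediate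
13 | 1,3-bis{2,4,6-trimethoxy-3-[(2-hydroxy-3,3-dimethyl-4,6-dioxocyclohex-1-en-1-yl)methyl]benzyl}-2,4,6-trimethoxybenzene | CC1(C)C(=O)CC(=O)C(Cc2c(OC)cc(OC)c(Cc3c(OC)cc(OC)c(Cc4c(OC)cc(OC)c(CC5=C(O)C(C)(C)C(=O)CC5=O)c4OC)c3OC)c2OC)=C1O | intermediate
14 | 1,3-bis{2,4,6-trimethoxy-3-[(5-butanoyl-2,4-dihydroxy-3,3-dimethyl-6-oxocyclohexa-1,4-dien-1-yl)methyl]benzyl}-2,4,6-trimethoxybenzene | CCCC(=O)C1=C(O)C(C)(C)C(O)=C(Cc2c(OC)c(Cc3c(OC)c(Cc4c(OC)c(CC5=C(O)C(C)(C)C(O)=C(C(=O)CCC)C5=O)c(OC)cc4OC)c(OC)cc3OC)c(OC)cc2OC)C1=O | intermediate
15 | 14 with a butanoyl group at the free position of each of the three aryl rings (nona-O-methyl ether of the target) | CCCC(=O)C1=C(O)C(C)(C)C(O)=C(Cc2c(OC)c(Cc3c(OC)c(Cc4c(OC)c(CC5=C(O)C(C)(C)C(O)=C(C(=O)CCC)C5=O)c(OC)c(C(=O)CCC)c4OC)c(OC)c(C(=O)CCC)c3OC)c(OC)c(C(=O)CCC)c2OC)C1=O | intermediate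
16 | CNP0188003.0: three methylene-linked 5-butanoyl-2,4,6-trihydroxyphenylene rings (B, C, B′) capped by two methylene-linked butanoyl-4,4-dimethyl trione rings (A, A′) | CCCC(=O)C1=C(O)C(C)(C)C(O)=C(Cc2c(O)c(Cc3c(O)c(Cc4c(O)c(CC5=C(O)C(C)(C)C(O)=C(C(=O)CCC)C5=O)c(O)c(C(=O)CCC)c4O)c(O)c(C(=O)CCC)c3O)c(O)c(C(=O)CCC)c2O)C1=O | target

**Totals.** 11 steps in all; the longest linear sequence is 8 steps (1 → 4 → 5 → 6 → 7 → 13 → 14 → 15 → 16).

**Steps most likely to fail**

Step 8. The twofold annulation may stall at mixtures of mono- and bis-annulated material. The causes would be enolate lost by proton transfer to freshly formed diketone, O- in place of C-acylation, or incomplete closure on one arm. The fallback separates the two bond-forming events and removes all basic species from the acylation. It sets out from 7, which would be converted with LiN(i-Pr)2 and Me3SiCl in THF at −78 °C into the bis(trimethylsilyl enol ether) F1. This enol silane would be C-acylated by 10 under ZnCl2 in CH2Cl2/Et2O (acylation of a silyl enol ether by an acid chloride) to give the bis(diketo ester) 12, now isolated. Treatment of 12 with LiN(i-Pr)2 (5 equiv) in THF, −78 → 0 °C, should then effect the Dieckmann closure, and the route is rejoined at 13.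

Step 10. Acylation at the last, crowded position of each fully substituted trimethoxyaryl ring may be slow, and the Lewis acid may meanwhile cleave and redistribute the diarylmethane bridges. The fallback inverts the last two operations and sets out from 14. BBr3 in CH2Cl2 would cleave the nine ethers to give the nona-phenol F2, whose three phloroglucinol rings are far more nucleophilic and less hindered than their trimethyl ethers. These would be C-butyrylation substrates for butyric acid in BF3·OEt2, the standard acylation of phloroglucinols, which arrives directly at 16.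

Step 5. The aldehyde may be over-reduced to a methyl group, the arm ketones may undergo ionic hydrogenation, or the diarylmethyl cation may be captured by a further arene. The fallback replaces the cationic coupling by a stoichiometric polar one that builds both bridges from dialdehyde 4, and it sets out from 3. Ketalisation with ethylene glycol (TsOH, toluene, water removal) would give the dioxolane F3. Directed lithiation with n-BuLi/TMEDA in THF at 0 °C, between two methoxy groups, would give the aryllithium F4. Two equivalents of F4 would be added to dialdehyde 4 at −78 °C to give the bis(diarylmethanol) F5 as a diastereomer mixture of no consequence. Ionic deoxygenation with Et3SiH in wet CF3CO2H/CH2Cl2 at 0 °C, which also hydrolyses the dioxolanes, should then return the route to 7.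

**Further compounds**

F1 | step 8 | bis(trimethylsilyl enol ether) of 7, each arm as CH2=C(OSiMe3)– | C[Si](C)(C)OC(=C)CCc1c(OC)cc(OC)c(Cc2c(OC)cc(OC)c(Cc3c(OC)cc(OC)c(CCC(=C)O[Si](C)(C)C)c3OC)c2OC)c1OC
F2 | step 10 | nona-phenol of 14 (butanoyl triones, three unacylated phloroglucinol rings) | CCCC(=O)C1=C(O)C(C)(C)C(O)=C(Cc2c(O)c(Cc3c(O)c(Cc4c(O)c(CC5=C(O)C(C)(C)C(O)=C(C(=O)CCC)C5=O)c(O)cc4O)c(O)cc3O)c(O)cc2O)C1=O
F3 | step 5 | 2-methyl-2-[2-(2,4,6-trimethoxyphenyl)ethyl]-1,3-dioxolane | CC1(CCc2c(OC)cc(OC)cc2OC)OCCO1
F4 | step 5 | {2,4,6-trimethoxy-3-[2-(2-methyl-1,3-dioxolan-2-yl)ethyl]phenyl}lithium | CC1(CCc2c(OC)cc(OC)c([Li])c2OC)OCCO1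
F5 | step 5 | (2,4,6-trimethoxy-1,3-phenylene)bis({2,4,6-trimethoxy-3-[2-(2-methyl-1,3-dioxolan-2-yl)ethyl]phenyl}methanol), diastereomer mixture | COc1cc(OC)c(C(O)c2c(OC)cc(OC)c(CCC3(C)OCCO3)c2OC)c(OC)c1C(O)c1c(OC)cc(OC)c(CCC2(C)OCCO2)c1OC
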